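**Retrosynthetic overview**

- The route rests on ring A, the 4-pyranone of the chromone (O1, C2 with its methyl, C3, C4, C4a, C8a). It is dissected into the phenol oxygen and the iodine-bearing carbon of ring B (the chromone benzo ring), carbon monoxide (C4) and propyne (C3, C2, CH3), so one carbonylative alkynylation–cyclisation makes C4a–C4, C4–C3 and O1–C2.
- The CH2 bridge between ring B and ring C (the isochromanone arene) is cut at the ring C carbon: a C5 arylmagnesium adds to a silyl-protected 4-hydroxy-2,6-dimethoxybenzaldehyde and the carbinol is reduced ionically.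
- Lactone ring D with its (R)-C3 centre comes from atraric acid by lateral lithiation–acetylation, enzymatic ketone reduction and lactonisation.
- Order of ring formation: ring C is bought, ring D is closed in step 3, ring B is attached in steps 6–7, ring A is closed in step 10; BCl3 then frees the three phenols.

Key step: step 10

Assumption: rotation about the two aryl–CH2 bonds is taken as fast, so the two positions ortho to the ring B phenol are equivalent and mono-iodination can give only one product.

**Route**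

Step 1
Reactants: 1 atraric acid (methyl 2,4-dihydroxy-3,6-dimethylbenzoate)
Product: 2 methyl 2,4-bis(benzyloxy)-3,6-dimethylbenzoate
Conditions: BnBr, K2CO3, n-Bu4NI (cat.), DMF, 70 °C
Reagents that add atoms: benzyl bromide, BrCc1ccccc1
Why: Williamson ether synthesis on both phenols; the benzyl ethers should withstand the amide base, the Grignard reagent and the amine used later and are removed by BCl3 at the end.

Step 2
Reactants: 2 methyl 2,4-bis(benzyloxy)-3,6-dimethylbenzoate; 3 N-methoxy-N-methylacetamide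
Product: 5 methyl 2,4-bis(benzyloxy)-3-methyl-6-(2-oxopropyl)benzoate, via benzylic lithium species 4 (not isolated)
Conditions: LiN(i-Pr)2 (2.1 equiv), THF, −78 °C; then 3 (1.5 equiv), −78 → −40 °C; aq. NH4Cl
Reagents that add atoms: none
Why: Lateral lithiation of the ortho-toluate (the C6 methyl is the vinylogous α-position of the hindered ester) followed by acylation with a Weinreb amide, whose chelated tetrahedral adduct prevents over-addition.

Step 3
Reactants: 5 methyl 2,4-bis(benzyloxy)-3-methyl-6-(2-oxopropyl)benzoate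
Product: 7 (3R)-6,8-bis(benzyloxy)-3,7-dimethylisochroman-1-one, via (R)-hydroxy ester 6 (not isolated)
Conditions: alcohol dehydrogenase from Lactobacillus brevis, NADP+ (cat.), i-PrOH, MgCl2 (1 mM), phosphate buffer pH 7/DMSO, 30 °C; toluene extract, then p-TsOH·H2O (cat.), 70 °C
Reagents that add atoms: none
Why: Enzymatic asymmetric ketone reduction in which this NADPH-dependent dehydrogenase delivers hydride to the si face of a methyl ketone with one bulky substituent, setting C3 as (R), followed by acid-catalysed lactonisation (intramolecular transesterification) that closes ring D.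

Step 4
Reactants: 7 (3R)-6,8-bis(benzyloxy)-3,7-dimethylisochroman-1-one
Product: 8 (3R)-6,8-bis(benzyloxy)-5-iodo-3,7-dimethylisochroman-1-one
Conditions: NIS, TFA (cat.), MeCN, 0 °C → rt
Reagents that add atoms: N-iodosuccinimide, O=C1CCC(=O)N1I
Why: Electrophilic aromatic iodination; C5 is the only unsubstituted carbon of ring C and lies ortho and para to the two benzyloxy groups and meta to the lactone carbonyl.

Step 5
Reactants: 9 4-hydroxy-2,6-dimethoxybenzaldehyde
Product: 10 2,6-dimethoxy-4-(triisopropylsilyloxy)benzaldehyde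
Conditions: i-Pr3SiCl, imidazole, DMF, rt
Reagents that add atoms: chlorotriisopropylsilane, CC(C)[Si](Cl)(C(C)C)C(C)C
Why: Silylation of the phenol; the bulky aryl silyl ether should survive the Grignard addition and the acidic reduction and is removed selectively by fluoride.

Step 6
Reactants: 8 (3R)-6,8-bis(benzyloxy)-5-iodo-3,7-dimethylisochroman-1-one; 10 2,6-dimethoxy-4-(triisopropylsilyloxy)benzaldehyde
Product: 12 (3R)-6,8-bis(benzyloxy)-5-{hydroxy[2,6-dimethoxy-4-(triisopropylsilyloxy)phenyl]methyl}-3,7-dimethylisochroman-1-one (carbinol epimer mixture), via arylmagnesium chloride 11 (not isolated)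
Conditions: i-PrMgCl·LiCl (1.1 equiv), THF, −20 °C; then 10, −20 → 0 °C; aq. NH4Cl
Reagents that add atoms: none
Why: Iodine–magnesium exchange, accelerated by the ortho benzyloxy group and cold enough to spare the lactone, followed by Grignard 1,2-addition to the aldehyde; the new carbinol centre is formed without control and is removed in step 7.

Step 7
Reactants: 12 (3R)-6,8-bis(benzyloxy)-5-{hydroxy[2,6-dimethoxy-4-(triisopropylsilyloxy)phenyl]methyl}-3,7-dimethylisochroman-1-one
Product: 13 (3R)-6,8-bis(benzyloxy)-5-[2,6-dimethoxy-4-(triisopropylsilyloxy)benzyl]-3,7-dimethylisochroman-1-one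
Conditions: Et3SiH, TFA, CH2Cl2, 0 °C
Reagents that add atoms: none
Why: Ionic hydrogenation; acid ionises the doubly benzylic carbinol to a cation stabilised by the trioxygenated ring B and Et3SiH delivers hydride, leaving benzyl ethers, silyl ether and lactone intact.

Step 8
Reactants: 13 (3R)-6,8-bis(benzyloxy)-5-[2,6-dimethoxy-4-(triisopropylsilyloxy)benzyl]-3,7-dimethylisochroman-1-one
Product: 14 (3R)-6,8-bis(benzyloxy)-5-(4-hydroxy-2,6-dimethoxybenzyl)-3,7-dimethylisochroman-1-one
Conditions: n-Bu4NF, AcOH, THF, 0 °C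
Reagents that add atoms: none
Why: Fluoride-mediated desilylation of the aryl silyl ether; acetic acid buffers the phenoxide so that the lactone should not be opened.

Step 9
Reactants: 14 (3R)-6,8-bis(benzyloxy)-5-(4-hydroxy-2,6-dimethoxybenzyl)-3,7-dimethylisochroman-1-one
Product: 15 (3R)-6,8-bis(benzyloxy)-5-(4-hydroxy-3-iodo-2,6-dimethoxybenzyl)-3,7-dimethylisochroman-1-one
Conditions: NIS (1.0 equiv), p-TsOH·H2O (cat.), MeCN, −20 → 0 °C
Reagents that add atoms: N-iodosuccinimide, O=C1CCC(=O)N1I
Why: Electrophilic aromatic iodination ortho to the only free phenol; ring C has no free position, the two ortho sites of ring B are equivalent, and one equivalent of reagent at low temperature should limit di-iodination.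

Step 10
Reactants: 15 (3R)-6,8-bis(benzyloxy)-5-(4-hydroxy-3-iodo-2,6-dimethoxybenzyl)-3,7-dimethylisochroman-1-one; 16 propyne; 17 carbon monoxide
Product: 20 (3R)-6,8-bis(benzyloxy)-5-[(5,7-dimethoxy-2-methyl-4-oxo-4H-chromen-6-yl)methyl]-3,7-dimethylisochroman-1-one, via aryl ynone 18 (not isolated), via enaminone 19 (not isolated)
Conditions: PdCl2(PPh3)2 (5 mol%), CO (10 bar), propyne (3 equiv, THF solution), Et2NH/THF, 80 °C, autoclave
Reagents that add atoms: none
Why: Zerovalent palladium, formed in situ from PdCl2(PPh3)2, inserts into the C–I bond of 15, CO insertion gives the aroyl–palladium species, and amine-deprotonated propyne is coupled to it to release ynone 18 (C4a–C4 and C4–C3); diethylamine then adds in conjugate fashion to give enaminone 19, whose β-carbon is attacked by the neighbouring phenol oxygen with loss of diethylamine (O1–C2). The closest known reaction type is the palladium-catalysed carbonylative coupling of ortho-iodophenols with terminal alkynes in a secondary amine, which gives chromones and flavones. Ring A closes by a net 6-endo addition–elimination on the enaminone, the 5-exo path to the aurone being blocked because the amine already occupies the β-position. No stereocentre is formed and the remote (R)-C3 centre is not touched. The step needs CO insertion to outrun direct alkynylation, which CO pressure and the absence of copper should secure, and it needs the acyl group and O1 on the correct carbons, which is fixed because the iodine sits between the only free hydroxyl and a methoxy group of ring B while every other phenol is benzylated and cannot form an aryl ester.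

Step 11
Reactants: 20 (3R)-6,8-bis(benzyloxy)-5-[(5,7-dimethoxy-2-methyl-4-oxo-4H-chromen-6-yl)methyl]-3,7-dimethylisochroman-1-one
Product: 21 (3R)-6,8-dihydroxy-5-[(5-hydroxy-7-methoxy-2-methyl-4-oxo-4H-chromen-6-yl)methyl]-3,7-dimethylisochroman-1-one (CNP0180307.1)
Conditions: BCl3, pentamethylbenzene, CH2Cl2, −78 → 0 °C; then H2O
Reagents that add atoms: none
Why: Lewis acid ether cleavage; BCl3 removes both benzyl ethers (the benzyl cation is trapped by pentamethylbenzene) and, through the six-membered chelate with the C4 carbonyl, the C5 methyl ether, whereas the unchelated C7 methyl ether should react much more slowly.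

**Compound list**

1 | atraric acid (methyl 2,4-dihydroxy-3,6-dimethylbenzoate) | COC(=O)c1c(C)cc(O)c(C)c1O | starting material
2 | methyl 2,4-bis(benzyloxy)-3,6-dimethylbenzoate | COC(=O)c1c(C)cc(OCc2ccccc2)c(C)c1OCc1ccccc1 | intermediate
3 | N-methoxy-N-methylacetamide | CC(=O)N(C)OC | starting material
4 | methyl 2,4-bis(benzyloxy)-6-(lithiomethyl)-3-methylbenzoate | [Li]Cc1cc(OCc2ccccc2)c(C)c(OCc2ccccc2)c1C(=O)OC | intermediate
5 | methyl 2,4-bis(benzyloxy)-3-methyl-6-(2-oxopropyl)benzoate | COC(=O)c1c(CC(C)=O)cc(OCc2ccccc2)c(C)c1OCc1ccccc1 | intermediate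
6 | methyl 2,4-bis(benzyloxy)-6-[(2R)-2-hydroxypropyl]-3-methylbenzoate | COC(=O)c1c(C[C@@H](C)O)cc(OCc2ccccc2)c(C)c1OCc1ccccc1 | intermediate
7 | (3R)-6,8-bis(benzyloxy)-3,7-dimethylisochroman-1-one | C[C@@H]1Cc2cc(OCc3ccccc3)c(C)c(OCc3ccccc3)c2C(=O)O1 | intermediate
8 | (3R)-6,8-bis(benzyloxy)-5-iodo-3,7-dimethylisochroman-1-one | C[C@@H]1Cc2c(I)c(OCc3ccccc3)c(C)c(OCc3ccccc3)c2C(=O)O1 | intermediate
9 | 4-hydroxy-2,6-dimethoxybenzaldehyde | COc1cc(O)cc(OC)c1C=O | starting material
10 | 2,6-dimethoxy-4-(triisopropylsilyloxy)benzaldehyde | COc1cc(O[Si](C(C)C)(C(C)C)C(C)C)cc(OC)c1C=O | intermediate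
11 | [(3R)-6,8-bis(benzyloxy)-3,7-dimethyl-1-oxoisochroman-5-yl]magnesium chloride | C[C@@H]1Cc2c([Mg]Cl)c(OCc3ccccc3)c(C)c(OCc3ccccc3)c2C(=O)O1 | intermediate
12 | (3R)-6,8-bis(benzyloxy)-5-{hydroxy[2,6-dimethoxy-4-(triisopropylsilyloxy)phenyl]methyl}-3,7-dimethylisochroman-1-one (carbinol epimer mixture) | COc1cc(O[Si](C(C)C)(C(C)C)C(C)C)cc(OC)c1C(O)c1c(OCc2ccccc2)c(C)c(OCc2ccccc2)c2c1C[C@@H](C)OC2=O | intermediate
13 | (3R)-6,8-bis(benzyloxy)-5-[2,6-dimethoxy-4-(triisopropylsilyloxy)benzyl]-3,7-dimethylisochroman-1-one | COc1cc(O[Si](C(C)C)(C(C)C)C(C)C)cc(OC)c1Cc1c(OCc2ccccc2)c(C)c(OCc2ccccc2)c2c1C[C@@H](C)OC2=O | intermediate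
14 | (3R)-6,8-bis(benzyloxy)-5-(4-hydroxy-2,6-dimethoxybenzyl)-3,7-dimethylisochroman-1-one | COc1cc(O)cc(OC)c1Cc1c(OCc2ccccc2)c(C)c(OCc2ccccc2)c2c1C[C@@H](C)OC2=O | intermediate
15 | (3R)-6,8-bis(benzyloxy)-5-(4-hydroxy-3-iodo-2,6-dimethoxybenzyl)-3,7-dimethylisochroman-1-one | COc1cc(O)c(I)c(OC)c1Cc1c(OCc2ccccc2)c(C)c(OCc2ccccc2)c2c1C[C@@H](C)OC2=O | intermediate
16 | propyne | CC#C | starting material
17 | carbon monoxide | [C-]#[O+] | starting material
18 | (3R)-6,8-bis(benzyloxy)-5-[3-(but-2-ynoyl)-4-hydroxy-2,6-dimethoxybenzyl]-3,7-dimethylisochroman-1-one | CC#CC(=O)c1c(O)cc(OC)c(Cc2c(OCc3ccccc3)c(C)c(OCc3ccccc3)c3c2C[C@@H](C)OC3=O)c1OC | intermediate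
19 | (3R)-6,8-bis(benzyloxy)-5-{3-[3-(diethylamino)but-2-enoyl]-4-hydroxy-2,6-dimethoxybenzyl}-3,7-dimethylisochroman-1-one (alkene geometry not defined) | CCN(CC)C(C)=CC(=O)c1c(O)cc(OC)c(Cc2c(OCc3ccccc3)c(C)c(OCc3ccccc3)c3c2C[C@@H](C)OC3=O)c1OC | intermediate
20 | (3R)-6,8-bis(benzyloxy)-5-[(5,7-dimethoxy-2-methyl-4-oxo-4H-chromen-6-yl)methyl]-3,7-dimethylisochroman-1-one | COc1cc2oc(C)cc(=O)c2c(OC)c1Cc1c(OCc3ccccc3)c(C)c(OCc3ccccc3)c2c1C[C@@H](C)OC2=O | intermediate
21 | (3R)-6,8-dihydroxy-5-[(5-hydroxy-7-methoxy-2-methyl-4-oxo-4H-chromen-6-yl)methyl]-3,7-dimethylisochroman-1-one (CNP0180307.1) | COc1cc2oc(C)cc(=O)c2c(O)c1Cc1c(O)c(C)c(O)c2c1C[C@@H](C)OC2=O | target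

**Step count**

Total: 11 steps. Longest linear sequence: 10 steps (steps 1–4 and 6–11 from atraric acid); step 5 is a one-step side branch.

**Steps most likely to fail**

1. Step 10. The aroyl–palladium species may be captured by diethylamine to give an amide. Direct alkynylation without CO insertion may lead to a 2-methylbenzofuran. Oxidative addition at the doubly ortho-substituted C–I bond may be slow, and the amine may slowly open the lactone at the temperature needed. Fallback, from 15 back to 20: Stille coupling of 15 with tributyl(1-ethoxyvinyl)stannane (Pd(PPh3)4, CuI, dioxane, 90 °C) should give the enol ether (3R)-6,8-bis(benzyloxy)-5-[3-(1-ethoxyvinyl)-4-hydroxy-2,6-dimethoxybenzyl]-3,7-dimethylisochroman-1-one F1. Dilute aqueous HCl in THF hydrolyses it to the ortho-hydroxyacetophenone (3R)-5-(3-acetyl-4-hydroxy-2,6-dimethoxybenzyl)-6,8-bis(benzyloxy)-3,7-dimethylisochroman-1-one F2. Heating F2 with N,N-dimethylacetamide dimethyl acetal in toluene should give the enaminone (3R)-6,8-bis(benzyloxy)-5-{3-[3-(dimethylamino)but-2-enoyl]-4-hydroxy-2,6-dimethoxybenzyl}-3,7-dimethylisochroman-1-one F3, which closes to chromone 20 with loss of dimethylamine on further heating or on brief treatment with acetic acid.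

2. Step 6. Iodine–magnesium exchange at the electron-rich, doubly flanked C5 may be slow at a temperature that still spares the lactone, and addition of the hindered arylmagnesium to the hindered, electron-rich aldehyde may be sluggish, so protonated arene or lactone attack may take over. Fallback, from 7 and 10 back to 13: NaBH4 in MeOH reduces 10 to the benzylic alcohol [2,6-dimethoxy-4-(triisopropylsilyloxy)phenyl]methanol F4. Friedel–Crafts benzylation of an excess of lactone 7 with F4 (Sc(OTf)3 cat., CH2Cl2/hexafluoroisopropanol, 0 °C) should alkylate C5, the only free position of ring C, and give 13 directly. The bulky silyl ether shields the ring B positions that would otherwise lead to self-alkylation.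

3. Step 3. The bulky bis-benzyl ketone may be a poor substrate for the dehydrogenase, giving low conversion or eroded enantioselectivity. Fallback, from 5 back to 7: NaBH4 (MeOH/THF, −10 °C, cold AcOH quench) gives the racemic hydroxy ester methyl 2,4-bis(benzyloxy)-6-(2-hydroxypropyl)-3-methylbenzoate F5. Kinetic resolution by lipase-catalysed acylation (Candida antarctica lipase B, vinyl acetate, MTBE, 30 °C) should acylate the (R)-alcohol, giving methyl 6-[(2R)-2-acetoxypropyl]-2,4-bis(benzyloxy)-3-methylbenzoate F6 and leaving methyl 2,4-bis(benzyloxy)-6-[(2S)-2-hydroxypropyl]-3-methylbenzoate F7, which is separated by chromatography. K2CO3 in MeOH cleaves the acetate of F6 to 6, which lactonises in the same flask to 7.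

**Further compounds**

F1 | step 10 | (3R)-6,8-bis(benzyloxy)-5-[3-(1-ethoxyvinyl)-4-hydroxy-2,6-dimethoxybenzyl]-3,7-dimethylisochroman-1-one | CCOC(=C)c1c(O)cc(OC)c(Cc2c(OCc3ccccc3)c(C)c(OCc3ccccc3)c3c2C[C@@H](C)OC3=O)c1OC
F2 | step 10 | (3R)-5-(3-acetyl-4-hydroxy-2,6-dimethoxybenzyl)-6,8-bis(benzyloxy)-3,7-dimethylisochroman-1-one | CC(=O)c1c(O)cc(OC)c(Cc2c(OCc3ccccc3)c(C)c(OCc3ccccc3)c3c2C[C@@H](C)OC3=O)c1OC
F3 | step 10 | (3R)-6,8-bis(benzyloxy)-5-{3-[3-(dimethylamino)but-2-enoyl]-4-hydroxy-2,6-dimethoxybenzyl}-3,7-dimethylisochroman-1-one | CN(C)C(C)=CC(=O)c1c(O)cc(OC)c(Cc2c(OCc3ccccc3)c(C)c(OCc3ccccc3)c3c2C[C@@H](C)OC3=O)c1OC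
F4 | step 6 | [2,6-dimethoxy-4-(triisopropylsilyloxy)phenyl]methanol | COc1cc(O[Si](C(C)C)(C(C)C)C(C)C)cc(OC)c1CO
F5 | step 3 | racemic methyl 2,4-bis(benzyloxy)-6-(2-hydroxypropyl)-3-methylbenzoate | COC(=O)c1c(CC(C)O)cc(OCc2ccccc2)c(C)c1OCc1ccccc1
F6 | step 3 | methyl 6-[(2R)-2-acetoxypropyl]-2,4-bis(benzyloxy)-3-methylbenzoate | COC(=O)c1c(C[C@@H](C)OC(C)=O)cc(OCc2ccccc2)c(C)c1OCc1ccccc1
F7 | step 3 | methyl 2,4-bis(benzyloxy)-6-[(2S)-2-hydroxypropyl]-3-methylbenzoate | COC(=O)c1c(C[C@H](C)O)cc(OCc2ccccc2)c(C)c1OCc1ccccc1
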